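A stirred, isothermal vessel receives partner at a steady rate into substrate. Two earlier runs, eta and theta, were read at other substrate charges.

| flask | substrate | partner | remark | time |
|---|---|---|---|---|
| eta | 18 mM | 2.5 equiv (fed, over 8.0 min) | run made earlier |  |
| theta | 70 mM | 2.5 equiv (fed, over 8.0 min) | run made earlier |  |
| flask | 35 mM | 2.50 equiv (fed, over 8.0 min) |  | 8.0 min |

| run | time / min | substrate / % | mono adduct / % |
|---|---|---|---|
| eta | 0.667 | 98 | 1 |
| eta | 2.00 | 98 | 2 |
| eta | 4.00 | 97 | 3 |
| eta | 6.00 | 94 | 3 |
| eta | 8.00 | 97 | 8 |
| theta | 1.50 | 98 | 1 |
| theta | 3.00 | 88 | 5 |
| theta | 5.00 | 83 | 8 |
| theta | 6.00 | 86 | 10 |
| theta | 8.00 | 72 | 16 |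

(scatter of a reading: 2 percentage points)

- for by-product the idle adduct is counted in
- the numbers in the tables scatter with a standard deviation of 2 percentage points
- reactions considered so far: partner -> decomposed reagent; substrate + partner -> mono adduct + by-product; partner + mono adduct -> double product + by-product; substrate + by-product <-> idle adduct

1. the substrate standing at 8.0 min, as a percentage of the substrate charged
2. the mono adduct standing at 8.0 min, as a percentage of the substrate charged
3. the double product standing at 8.0 min, as a percentage of the substrate charged

Take first the main step alone, substrate with partner. Partner goes in at the same equivalents over the same feed time in these flasks, so its standing concentration should follow the substrate charge, and the substrate lifetime τ, a pseudo-first-order time averaged over the feed, should shorten in inverse proportion to that charge. Pooling the end readings of mono adduct from both runs gives, for this flask: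

τ = reading time × summed run charges ÷ summed mono adduct ÷ flask charge = 83.8 min

feed time ÷ τ = 0.0955 lifetimes, so mono adduct ≈ 9.55% and substrate ≈ 90.4%

Add the decomposition of partner. As a step of first order it should take about the same share of partner in these flasks over the same feed, and the readings behind τ were taken with it running, so this reckoning adds no separate correction for it.

Then add the losses to double product and idle adduct, which the readings cannot separate. The end readings of the theta run leave 12.0% of its substrate unaccounted for, a figure that carries their scatter. Scaled from there by the square of the charge ratio, that loss is 3.00% in this flask, and by its first power 6.00%, so this reckoning estimates substrate in a range from about 84.5% to 87.5%.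

The forecast, expecting “fractional conversion roughly proportional to concentration”, gave substrate 88%, mono adduct 9% and double product 1%. Its substrate stands just above that range, and its mono adduct just below the figure from τ.

The flask gives substrate 84.3%, mono adduct 9.71% and double product 1.09%.

    partner → decomposed reagent (k = 0.0840 /min)
    substrate + partner → mono adduct + by-product (k = 0.430 /M/min)
    partner + mono adduct → double product + by-product (k = 0.770 /M/min)
    substrate + by-product ⇌ idle adduct, settled at all times (K = 24.0 /M)

Mono adduct stands close to the 9.55% counted from τ, but this flask has not come to rest. At 5.45 min the main step's half-life of substrate is 35 min, long against the 8.0 min of the run, and 69% of the partner charge still stands unbound at 8.00 min. Decomposition, with a half-life of 8.3 min, has 8.67 half-lives more before 80.0 min, when 0.0574% of that charge remains. By then substrate has fallen to 58.3%, mono adduct has reached 20.6% and double product 8.66%.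

In a neighbouring flask with 14 mM of substrate and the same equivalents, τ stretches to 210 min, so the feed covers 0.0382 lifetimes and mono adduct should stand near 3.82%. That flask gives 4.46%.

The readings come from a simulation with made-up constants, and the scatter is random.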